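- Double product is what is asked, and its rate of gain in the maple run can be read between neighbouring readings, as a share of the substrate charged per minute; the asked flask is that same run carried on to 8.0 min.

common to all: substrate 0.011 M

| run | reagent | temperature | remark | time |
|---|---|---|---|---|
| maple | 1.2 equiv | 25 °C | the very flask that is asked about, followed so far |  |
| cedar | 1.2 equiv | 10 °C | run made earlier |  |
| flask | 1.20 equiv | 25 °C |  | 8.0 min |

| run | time / min | double product / % | substrate / % |
|---|---|---|---|
| maple | 0.500 | 9.9 | 63.5 |
| maple | 0.833 | 16.2 | 54.0 |
| maple | 1.33 | 23.3 | 45.5 |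
| maple | 2.00 | 30.3 | 38.6 |
| maple | 3.00 | 35.9 | 32.3 |
| maple | 4.00 | 39.4 | 29.9 |
| maple | 6.00 | 41.7 | 27.9 |
| cedar | 1.00 | 10.1 | 63.8 |
| cedar | 2.00 | 18.3 | 52.1 |
| cedar | 3.00 | 24.1 | 45.8 |
| cedar | 4.00 | 28.7 | 40.9 |
| cedar | 6.00 | 34.9 | 35.5 |
| cedar | 8.00 | 38.8 | 31.8 |
| cedar | 12.0 | 42.6 | 29.3 |

(standard deviation of a reading: 0.3 percentage points)

- double product, in percent of the substrate first charged, at 8.0 min
- what to do for the largest gain in double product; "none" if nothing gains more than 2 percentage points (Wednesday's / Tuesday's / Saturday's / Friday's / none)
- double product present, in percent of the substrate first charged, after Wednesday's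
- double product present, in percent of the substrate first charged, after Tuesday's

- Wednesday's: at 8.0 min take out 90 % of the released group then present, then wait 4.0 min
- Tuesday's: change nothing and wait 4.0 min more
- Saturday's: at 8.0 min raise the temperature by 25 K, then wait 4.0 min
- Friday's: at 8.0 min add reagent, 50.0 % of the amount charged, then wait 4.0 min

- the volume of additions can be left aside

- Between the first two maple readings double product gains 0.189 min⁻¹, between 3.00 min and 4.00 min it gains 0.0350 min⁻¹, and over the last maple interval 0.0115 min⁻¹, so the rate slows by a factor 5.40 and then by 3.04, together 16.4.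
- Each substrate lost draws one reagent and each double product formed draws another, so the summed rate of maple's reagent draw is read from both columns, and it slows by a factor 22.1; with 1.20 equiv charged against two steps, this reckoning takes reagent as the limiting reagent.
- From the first and last of these rates, taken at the middles of their intervals, comes the rate halving time, the time in which the gain of double product falls by a factor of two: 1.07 min.
- The gain still to come at any moment is then the rate at that moment times the halving time over ln(2), which leaves 0.93 percentage points after 6.00 min and an end near 42.6 %.
- This reckoning therefore puts the flask at 42.4 % at 8.0 min, and waiting 4.0 min more adds 0.24 points, less than the margin of 2 points, so it drops Tuesday's and, having taken reagent as limiting, chooses the added reagent of Friday's.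
- The forecast gives 43 %, 45 % after Wednesday's and 43.5 % after Tuesday's, and picks Friday's for “a gain far larger than any other option”, its 43 % standing above this reckoning's 42.4 %.
- The flask gives 43.0 % at 8.0 min, 43.4 % after Wednesday's and 43.4 % after Tuesday's, and the best step is Friday's, with a gain of 25 points.

    substrate + reagent → first product + released group (k = 2.60 M⁻¹ s⁻¹, Ea = 44.0 kJ mol⁻¹)
    reagent + first product → double product + released group (k = 3.50 M⁻¹ s⁻¹, Ea = 40.0 kJ mol⁻¹)
    reagent + double product → tris adduct + released group (k = 0.150 M⁻¹ s⁻¹, Ea = 59.0 kJ mol⁻¹)
    double product → over-reaction product (k = 1.00 × 10⁻⁵ s⁻¹, Ea = 103 kJ mol⁻¹)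
    reagent ⇌ dormant form (K = 1.10, k = 0.0750 s⁻¹, Ea = 76.0 kJ mol⁻¹, ΔH = 9.00 kJ mol⁻¹)
    (constants at 25 °C)

- Waiting gains the flask 0.38 points against the reckoned 0.24 points, with reagent at 0.39 % of its own charge at 8.00 min. The neighbouring flask is the same one read at 2.0 min: running the halving time back from the end, with the first rate, gives 30.3 %, and that flask holds 29.9 % of double product.

All runs are simulated for an exercise, noise included.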